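## Retrosynthetic overview

- **Feature:** ring A of the flavone half (C4a, C5, C6, C7, C8, C8a, with OH on C5 and C7 and O1 on C8a) is a phloroglucinol fused to pyranone ring C along C4a–C8a. This is the alternating oxygen pattern of a folded poly-β-carbonyl chain, and ring C already stores the chain carbons C2, C4 and C8a.
- **Key disconnection:** cutting the flavone C4a–C5 bond unfolds ring A to a CH2–CO–CH2–CO2t-Bu side chain on C2 of a monocyclic 6-aryl-4-pyranone. In the forward sense an acylketene acylates pyranone C3.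
- **Biaryl bond C3′–C8″:** Suzuki–Miyaura coupling of the bromoaryl pyranone keto ester with 8-borylated 5,7-di-O-benzylbiochanin A.
- **Pyranone fragment:** the side chain is grown on the pyranone methyl group from CO2 and a malonate half ester. The pyranone comes from acetylacetone dianion and methyl 3-bromo-4-methoxybenzoate.
- **Ring order:** flavone ring C first (as a free 4-pyranone), the isoflavone rings bought with biochanin A, flavone ring A last, then debenzylation.

Key step: step 9

Assumption: the target SMILES has no stereocentre and no descriptor for the C3′–C8″ axis, so the biaryl is made without control of axial configuration.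

## Route

Step 1
Reactants: 1 methyl 3-bromo-4-methoxybenzoate; 2 pentane-2,4-dione
Product: 4 1-(3-bromo-4-methoxyphenyl)hexane-1,3,5-trione, via acetylacetone dianion 3 (not isolated)
Conditions: 2 (2.1 equiv), LiN(i-Pr)2 (4.4 equiv), THF, −78 → 0 °C; then 1, 0 °C → rt; 1 M HCl
Reagents that add atoms: none
Why: Claisen-type γ-acylation of a β-diketone dianion, in which the terminal carbanion of 3 attacks the non-enolisable aromatic ester, the second equivalent of 3 takes up the acidic protons of the triketone, and no alkyllithium is present to exchange the aryl bromide.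

Step 2
Reactants: 4 1-(3-bromo-4-methoxyphenyl)hexane-1,3,5-trione
Product: 5 2-(3-bromo-4-methoxyphenyl)-6-methyl-4H-pyran-4-one
Conditions: conc. H2SO4, 0 °C; pour on ice
Reagents that add atoms: none
Why: Acid-catalysed cyclodehydration of a 1,3,5-triketone, the standard 4-pyranone synthesis, in which the enol oxygen of one outer carbonyl adds to the other outer carbonyl and water is lost while the bromide and methyl ether are inert at 0 °C.

Step 3
Reactants: 5 2-(3-bromo-4-methoxyphenyl)-6-methyl-4H-pyran-4-one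
Product: 7 2-[6-(3-bromo-4-methoxyphenyl)-4-oxo-4H-pyran-2-yl]acetic acid, via lithium dienolate 6 (not isolated)
Conditions: LiN(SiMe3)2 (1.1 equiv), THF, −78 °C; cannulate into CO2-saturated THF, −78 → −20 °C; cold 1 M HCl to pH 3; used without heating
Reagents that add atoms: carbon dioxide, O=C=O
Why: Lateral (vinylogous) deprotonation of a 2-methyl-4-pyranone gives dienolate 6, which is carboxylated at its exocyclic carbon; inverse addition into excess CO2 limits proton exchange with the product and cold acidification avoids decarboxylation.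

Step 4
Reactants: 7 2-[6-(3-bromo-4-methoxyphenyl)-4-oxo-4H-pyran-2-yl]acetic acid; 8 3-tert-butoxy-3-oxopropanoic acid (mono-tert-butyl malonate)
Product: 10 tert-butyl 4-[6-(3-bromo-4-methoxyphenyl)-4-oxo-4H-pyran-2-yl]-3-oxobutanoate, via acyl imidazolide 9 (not isolated)
Conditions: CDI (1,1′-carbonyldiimidazole, 1.1 equiv), THF, 0 °C → rt; then add to 8 (2.5 equiv), MgCl2 (2.5 equiv), Et3N (5 equiv), MeCN, rt; cold 0.5 M HCl
Reagents that add atoms: none
Why: Masamune–Brooks homologation, in which imidazolide 9 C-acylates the magnesium-chelated malonate half ester and decarboxylation gives the β-keto ester under nearly neutral conditions, avoiding a strongly basic ester enolate that would only deprotonate the doubly activated CH2 next to the pyranone.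

Step 5
Reactants: 11 biochanin A (5,7-dihydroxy-3-(4-methoxyphenyl)-4H-chromen-4-one)
Product: 12 5,7-bis(benzyloxy)-3-(4-methoxyphenyl)-4H-chromen-4-one
Conditions: BnBr (3 equiv), K2CO3 (4 equiv), DMF, 60 °C
Reagents that add atoms: benzyl bromide, BrCc1ccccc1
Why: Williamson etherification, where warm DMF and excess reagent are needed for the 5-OH that is hydrogen-bonded to C4=O, and carbonate is too poor a nucleophile to open isoflavone ring C.

Step 6
Reactants: 12 5,7-bis(benzyloxy)-3-(4-methoxyphenyl)-4H-chromen-4-one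
Product: 13 5,7-bis(benzyloxy)-8-iodo-3-(4-methoxyphenyl)-4H-chromen-4-one
Conditions: NIS (1.05 equiv), TFA (0.3 equiv), MeCN/CH2Cl2, 0 °C → rt, dark
Reagents that add atoms: N-iodosuccinimide, O=C1CCC(=O)N1I
Why: Electrophilic aromatic iodination, in which C8 (ortho to O1 and 7-OBn, para to 5-OBn) is the usual halogenation site of 5,7-dialkoxychromones, C6 is shielded between two benzyloxy groups, and the anisyl ring is less activated than the trioxygenated ring A.

Step 7
Reactants: 13 5,7-bis(benzyloxy)-8-iodo-3-(4-methoxyphenyl)-4H-chromen-4-one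
Product: 14 5,7-bis(benzyloxy)-3-(4-methoxyphenyl)-8-(4,4,5,5-tetramethyl-1,3,2-dioxaborolan-2-yl)-4H-chromen-4-one
Conditions: B2pin2 (1.5 equiv), PdCl2(dppf) (5 mol %), KOAc (3 equiv), 1,4-dioxane, 85 °C
Reagents that add atoms: bis(pinacolato)diboron, CC1(C)OB(B2OC(C)(C)C(C)(C)O2)OC1(C)C
Why: Miyaura borylation (oxidative addition of the aryl iodide to zerovalent palladium, acetate-assisted transmetalation from B2pin2, reductive elimination), with KOAc too weak to damage the isoflavone or to promote homocoupling.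

Step 8
Reactants: 10 tert-butyl 4-[6-(3-bromo-4-methoxyphenyl)-4-oxo-4H-pyran-2-yl]-3-oxobutanoate; 14 5,7-bis(benzyloxy)-3-(4-methoxyphenyl)-8-(4,4,5,5-tetramethyl-1,3,2-dioxaborolan-2-yl)-4H-chromen-4-one
Product: 15 tert-butyl 4-[6-(3-{5,7-bis(benzyloxy)-3-(4-methoxyphenyl)-4-oxo-4H-chromen-8-yl}-4-methoxyphenyl)-4-oxo-4H-pyran-2-yl]-3-oxobutanoate
Conditions: 14 (1.5 equiv), Pd(OAc)2 (5 mol %), SPhos (2-dicyclohexylphosphino-2′,6′-dimethoxybiphenyl, 10 mol %), K3PO4 (4 equiv), THF/H2O 10:1, 50 °C; pH 5 buffer work-up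
Reagents that add atoms: none
Why: Suzuki–Miyaura coupling, in which the bulky electron-rich biarylphosphine lets the tri-ortho-substituted biaryl form at 50 °C, a temperature at which the tert-butyl β-keto ester (held as its potassium enolate) does not yet lose tert-butanol and phosphate opens neither pyranone ring.

Step 9
Reactants: 15 tert-butyl 4-[6-(3-{5,7-bis(benzyloxy)-3-(4-methoxyphenyl)-4-oxo-4H-chromen-8-yl}-4-methoxyphenyl)-4-oxo-4H-pyran-2-yl]-3-oxobutanoate
Product: 19 5,7-bis(benzyloxy)-8-[5-(5,7-dihydroxy-4-oxo-4H-chromen-2-yl)-2-methoxyphenyl]-3-(4-methoxyphenyl)-4H-chromen-4-one, via acylketene 16 (not isolated), via dienylketene enol 17 (not isolated), via ring-closed dienedione 18 (not isolated)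
Conditions: dry degassed PhMe (final 0.002 M), 15 added slowly at reflux (110 °C), slow distillation of PhMe/t-BuOH with make-up solvent, N2
Reagents that add atoms: none
Why: Proposed new method: neutral heating expels tert-butanol from 15 in the way established for tert-butyl acetoacetates and gives acylketene 16, whose enol 17 is a dienylketene that ends in the pyranone C2=C3 bond. A thermal disrotatory six-electron electrocyclisation, in polar terms a 6-(enolendo)-exo-dig C-acylation of the nucleophilic vinylogous-ester carbon C3 by the ketene carbon, forms the flavone C4a–C5 bond and closes ring A as dienedione 18, and a proton shift from the doubly activated C4a to oxygen makes ring A aromatic in 19. The closest known reaction types are carbon acylation by thermally generated acylketenes (from tert-butyl β-keto esters or dioxinones), the dienylketene-to-phenol closure of benzannulation chemistry, the Claisen cyclisation of β-polyketo esters to acylphloroglucinols and the closure of 4-aryl-3-oxobutanoates to naphthalene-1,3-diols, but C3 of a 4-pyranone has not served as the terminus. No stereocentre results, because the sp3 centre C4a of 18 is erased by tautomerisation. Closure at C3 must outrun ketene dimerisation and capture by tert-butanol, water or the phenols of 19: high dilution, dry solvent and removal of tert-butanol serve this, capture by alcohols and phenols is reversible at 110 °C whereas aromatisation is not, and the pyranone ring fixes the other chain carbonyls so that only this one six-membered fold exists. The neutral medium leaves the base-sensitive isoflavone ring C, the benzyl ethers and the methyl ethers untouched.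

Step 10
Reactants: 19 5,7-bis(benzyloxy)-8-[5-(5,7-dihydroxy-4-oxo-4H-chromen-2-yl)-2-methoxyphenyl]-3-(4-methoxyphenyl)-4H-chromen-4-one
Product: 20 5,7-dihydroxy-8-[5-(5,7-dihydroxy-4-oxo-4H-chromen-2-yl)-2-methoxyphenyl]-3-(4-methoxyphenyl)-4H-chromen-4-one (CNP0117905.0)
Conditions: BCl3 (8 equiv), pentamethylbenzene (6 equiv), CH2Cl2, −78 → −30 °C; H2O
Reagents that add atoms: none
Why: Lewis-acid debenzylation with a non-basic cation scavenger, in which BCl3 ionises the aryl benzyl ethers, pentamethylbenzene takes up the benzyl cation by Friedel–Crafts alkylation so the electron-rich rings are not C-benzylated, and the two non-chelated aryl methyl ethers and the reducible isoflavone C2=C3 bond survive at low temperature.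

## Compound list

In 16–18, Ar = 3-{5,7-bis(benzyloxy)-3-(4-methoxyphenyl)-4-oxo-4H-chromen-8-yl}-4-methoxyphenyl.

1 | methyl 3-bromo-4-methoxybenzoate | COC(=O)c1ccc(OC)c(Br)c1 | starting material
2 | pentane-2,4-dione | CC(=O)CC(C)=O | starting material
3 | acetylacetone dianion, dilithium salt (not isolated) | [Li+].[Li+].[CH2-]C(=O)[CH-]C(C)=O | intermediate
4 | 1-(3-bromo-4-methoxyphenyl)hexane-1,3,5-trione | CC(=O)CC(=O)CC(=O)c1ccc(OC)c(Br)c1 | intermediate
5 | 2-(3-bromo-4-methoxyphenyl)-6-methyl-4H-pyran-4-one | Cc1cc(=O)cc(-c2ccc(OC)c(Br)c2)o1 | intermediate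
6 | lithium 6-(3-bromo-4-methoxyphenyl)-2-methylidene-2H-pyran-4-olate (not isolated) | [Li+].C=C1C=C([O-])C=C(-c2ccc(OC)c(Br)c2)O1 | intermediate
7 | 2-[6-(3-bromo-4-methoxyphenyl)-4-oxo-4H-pyran-2-yl]acetic acid | O=C(O)Cc1cc(=O)cc(-c2ccc(OC)c(Br)c2)o1 | intermediate
8 | 3-tert-butoxy-3-oxopropanoic acid (mono-tert-butyl malonate) | CC(C)(C)OC(=O)CC(=O)O | starting material
9 | 2-(3-bromo-4-methoxyphenyl)-6-[2-(imidazol-1-yl)-2-oxoethyl]-4H-pyran-4-one (not isolated) | O=C(Cc1cc(=O)cc(-c2ccc(OC)c(Br)c2)o1)n1ccnc1 | intermediate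
10 | tert-butyl 4-[6-(3-bromo-4-methoxyphenyl)-4-oxo-4H-pyran-2-yl]-3-oxobutanoate | CC(C)(C)OC(=O)CC(=O)Cc1cc(=O)cc(-c2ccc(OC)c(Br)c2)o1 | intermediate
11 | biochanin A | COc1ccc(-c2coc3cc(O)cc(O)c3c2=O)cc1 | starting material
12 | 5,7-bis(benzyloxy)-3-(4-methoxyphenyl)-4H-chromen-4-one | COc1ccc(-c2coc3cc(OCc4ccccc4)cc(OCc4ccccc4)c3c2=O)cc1 | intermediate
13 | 5,7-bis(benzyloxy)-8-iodo-3-(4-methoxyphenyl)-4H-chromen-4-one | COc1ccc(-c2coc3c(I)c(OCc4ccccc4)cc(OCc4ccccc4)c3c2=O)cc1 | intermediate
14 | 5,7-bis(benzyloxy)-3-(4-methoxyphenyl)-8-(4,4,5,5-tetramethyl-1,3,2-dioxaborolan-2-yl)-4H-chromen-4-one | COc1ccc(-c2coc3c(B4OC(C)(C)C(C)(C)O4)c(OCc4ccccc4)cc(OCc4ccccc4)c3c2=O)cc1 | intermediate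
15 | tert-butyl 4-[6-(3-{5,7-bis(benzyloxy)-3-(4-methoxyphenyl)-4-oxo-4H-chromen-8-yl}-4-methoxyphenyl)-4-oxo-4H-pyran-2-yl]-3-oxobutanoate | CC(C)(C)OC(=O)CC(=O)Cc1cc(=O)cc(-c2ccc(OC)c(-c3c(OCc4ccccc4)cc(OCc4ccccc4)c4c(=O)c(-c5ccc(OC)cc5)coc34)c2)o1 | intermediate
16 | 4-[6-(Ar)-4-oxo-4H-pyran-2-yl]but-1-ene-1,3-dione, the acylketene (not isolated) | O=C=CC(=O)Cc1cc(=O)cc(-c2ccc(OC)c(-c3c(OCc4ccccc4)cc(OCc4ccccc4)c4c(=O)c(-c5ccc(OC)cc5)coc34)c2)o1 | intermediate
17 | (3E)-3-hydroxy-4-[6-(Ar)-4-oxo-4H-pyran-2-yl]buta-1,3-dien-1-one, ketenyl and pyranyl groups cis (not isolated) | O=C=C/C(O)=C\c1cc(=O)cc(-c2ccc(OC)c(-c3c(OCc4ccccc4)cc(OCc4ccccc4)c4c(=O)c(-c5ccc(OC)cc5)coc34)c2)o1 | intermediate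
18 | 2-(Ar)-7-hydroxy-4aH-chromene-4,5-dione, racemic at the transient C4a (not isolated) | O=C1C=C(O)C=C2OC(-c3ccc(OC)c(-c4c(OCc5ccccc5)cc(OCc5ccccc5)c5c(=O)c(-c6ccc(OC)cc6)coc45)c3)=CC(=O)C12 | intermediate
19 | 5,7-bis(benzyloxy)-8-[5-(5,7-dihydroxy-4-oxo-4H-chromen-2-yl)-2-methoxyphenyl]-3-(4-methoxyphenyl)-4H-chromen-4-one | COc1ccc(-c2coc3c(-c4cc(-c5cc(=O)c6c(O)cc(O)cc6o5)ccc4OC)c(OCc4ccccc4)cc(OCc4ccccc4)c3c2=O)cc1 | intermediate
20 | 5,7-dihydroxy-8-[5-(5,7-dihydroxy-4-oxo-4H-chromen-2-yl)-2-methoxyphenyl]-3-(4-methoxyphenyl)-4H-chromen-4-one (CNP0117905.0) | COc1ccc(-c2coc3c(-c4cc(-c5cc(=O)c6c(O)cc(O)cc6o5)ccc4OC)c(O)cc(O)c3c2=O)cc1 | target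

## Step count and risks

Total step count: 10.
Longest linear sequence: 7 (steps 1, 2, 3, 4, 8, 9, 10).

**Step 9 (key step).**
- What may go wrong:
  - The acylketene may be drained by dimerisation or by hydration followed by decarboxylation.
  - The ester may lose isobutene under catalysis by the acidic product.
  - Pyranone C3 may be too weak a nucleophile, so the ketene only returns to the ester.
- The fallback builds the flavone by classical 1,3-diketone chemistry. It sets out from 1 and 14 and comes back at 20.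
- Commercial 1-[2,4-bis(benzyloxy)-6-hydroxyphenyl]ethanone (CC(=O)c1c(O)cc(OCc2ccccc2)cc1OCc1ccccc1) is doubly deprotonated with LiN(SiMe3)2 in THF. It is C-acylated by ester 1 in a Baker–Venkataraman-type Claisen condensation to give 1-[2,4-bis(benzyloxy)-6-hydroxyphenyl]-3-(3-bromo-4-methoxyphenyl)propane-1,3-dione F1.
- p-TsOH in warm toluene cyclodehydrates this to 5,7-bis(benzyloxy)-2-(3-bromo-4-methoxyphenyl)-4H-chromen-4-one F2.
- Suzuki–Miyaura coupling of F2 with 14, using the catalyst of step 8, gives 5,7-bis(benzyloxy)-8-{5-[5,7-bis(benzyloxy)-4-oxo-4H-chromen-2-yl]-2-methoxyphenyl}-3-(4-methoxyphenyl)-4H-chromen-4-one F3.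
- BCl3 and pentamethylbenzene then remove all four benzyl groups to give 20.

**Step 8.**
- What may go wrong:
  - The boronate, which sits on the most electron-rich carbon of ring A, may protodeboronate.
  - Transmetalation into a tri-ortho-substituted biaryl may be slow.
  - The β-keto ester enolate may chelate palladium or be C-arylated.
  - Base may unravel the pyranone.
- The fallback reverses the polarity and couples before the side chain is grown. It sets out from 5 and 13 and comes back at 15.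
- Miyaura borylation of 5 gives 2-[4-methoxy-3-(4,4,5,5-tetramethyl-1,3,2-dioxaborolan-2-yl)phenyl]-6-methyl-4H-pyran-4-one F4.
- Coupling of F4 with iodide 13 gives 5,7-bis(benzyloxy)-8-[2-methoxy-5-(6-methyl-4-oxo-4H-pyran-2-yl)phenyl]-3-(4-methoxyphenyl)-4H-chromen-4-one F5.
- Lateral deprotonation with the non-nucleophilic LiN(SiMe3)2 at −78 °C and a CO2 quench give 2-[6-(3-{5,7-bis(benzyloxy)-3-(4-methoxyphenyl)-4-oxo-4H-chromen-8-yl}-4-methoxyphenyl)-4-oxo-4H-pyran-2-yl]acetic acid F6.
- Masamune–Brooks homologation of F6 with CDI, 8, MgCl2 and Et3N gives 15.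

**Step 3.**
- What may go wrong:
  - The dienolate may add to unreacted pyranone (self-condensation).
  - Proton exchange with the carboxylate may stall conversion.
  - CO2 may be lost from the activated acetic acid during isolation.
- The fallback avoids strong base and the free acid. It sets out from 5, comes back at 10, and bypasses steps 3 and 4.
- Condensation of 5 with DMF dimethyl acetal (N-methylimidazole, 120 °C) gives 2-(3-bromo-4-methoxyphenyl)-6-[(E)-2-(dimethylamino)ethenyl]-4H-pyran-4-one F7.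
- Mild aqueous acid hydrolyses F7 to 2-[6-(3-bromo-4-methoxyphenyl)-4-oxo-4H-pyran-2-yl]acetaldehyde F8.
- A Roskamp reaction of F8 with tert-butyl diazoacetate and catalytic SnCl2 in CH2Cl2 gives 10.

## Further compounds

F1 | step 9 | 1-[2,4-bis(benzyloxy)-6-hydroxyphenyl]-3-(3-bromo-4-methoxyphenyl)propane-1,3-dione | COc1ccc(C(=O)CC(=O)c2c(O)cc(OCc3ccccc3)cc2OCc2ccccc2)cc1Br
F2 | step 9 | 5,7-bis(benzyloxy)-2-(3-bromo-4-methoxyphenyl)-4H-chromen-4-one | COc1ccc(-c2cc(=O)c3c(OCc4ccccc4)cc(OCc4ccccc4)cc3o2)cc1Br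
F3 | step 9 | 5,7-bis(benzyloxy)-8-{5-[5,7-bis(benzyloxy)-4-oxo-4H-chromen-2-yl]-2-methoxyphenyl}-3-(4-methoxyphenyl)-4H-chromen-4-one | COc1ccc(-c2coc3c(-c4cc(-c5cc(=O)c6c(OCc7ccccc7)cc(OCc7ccccc7)cc6o5)ccc4OC)c(OCc4ccccc4)cc(OCc4ccccc4)c3c2=O)cc1
F4 | step 8 | 2-[4-methoxy-3-(4,4,5,5-tetramethyl-1,3,2-dioxaborolan-2-yl)phenyl]-6-methyl-4H-pyran-4-one | Cc1cc(=O)cc(-c2ccc(OC)c(B3OC(C)(C)C(C)(C)O3)c2)o1
F5 | step 8 | 5,7-bis(benzyloxy)-8-[2-methoxy-5-(6-methyl-4-oxo-4H-pyran-2-yl)phenyl]-3-(4-methoxyphenyl)-4H-chromen-4-one | Cc1cc(=O)cc(-c2ccc(OC)c(-c3c(OCc4ccccc4)cc(OCc4ccccc4)c4c(=O)c(-c5ccc(OC)cc5)coc34)c2)o1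
F6 | step 8 | 2-[6-(3-{5,7-bis(benzyloxy)-3-(4-methoxyphenyl)-4-oxo-4H-chromen-8-yl}-4-methoxyphenyl)-4-oxo-4H-pyran-2-yl]acetic acid | O=C(O)Cc1cc(=O)cc(-c2ccc(OC)c(-c3c(OCc4ccccc4)cc(OCc4ccccc4)c4c(=O)c(-c5ccc(OC)cc5)coc34)c2)o1
F7 | step 3 | 2-(3-bromo-4-methoxyphenyl)-6-[(E)-2-(dimethylamino)ethenyl]-4H-pyran-4-one | CN(C)/C=C/c1cc(=O)cc(-c2ccc(OC)c(Br)c2)o1
F8 | step 3 | 2-[6-(3-bromo-4-methoxyphenyl)-4-oxo-4H-pyran-2-yl]acetaldehyde | O=CCc1cc(=O)cc(-c2ccc(OC)c(Br)c2)o1
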